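**Retrosynthetic overview** (numbering: C1 = CH2OBz carbon, main chain C1–C15 with methyls on C3, C7 and C15, lactone carbonyl C20 on C11)
1. Target ⇐ diol 24 (two acetylations) ⇐ C10=C11 by cross-metathesis of terminal alkene 12 (C1–C10 plus one extra CH2) with α-methylene lactone 22.
2. Lactone 22 ⇐ 2-deoxy-D-ribose: sugar C1–C5 become C20, C11, C12, C13, C14, so both ring stereocentres come from the chiral pool; a Wittig reaction adds C15 and a Mannich/elimination sequence adds the exo-methylene.
3. Alkene 12 ⇐ C4–C5 bond by vinylogous aldol–lactonisation of enal 5 (C5 = CHO) with the γ-carbon (C4) of ethyl 3-methylbut-2-enoate; the temporary 5,6-dihydro-2H-pyran-2-one (O, C1, C2, C3, C4, C5) can only hold a cis C2=C3, and its C5–O bond is then cut by Pd/hydride.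
4. Enabling feature: the Z C2=C3 alkene holds C1 and C4 cis, and C5 is both δ to C1 and allylic to C6=C7. An oxygen on C5 therefore closes a six-membered lactone onto C1 and later serves as an allylic carboxylate leaving group.
5. C8 (R) ⇐ Brown allylation of a C5 acetal-enal; ring order: temporary δ-lactone (closed in step 4, opened in step 5), then the γ-butyrolactone of the target (step 8, from the sugar).

Key step: step 4

Remark: (E)-4,4-dimethoxy-2-methylbut-2-enal 1 is assumed to be commercially available; 13 is written in its open-chain form; C5 of lactone 9 is formed as both epimers on purpose, because step 5 turns it into a CH2.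

**Step 1**
Reactants: 1 (E)-4,4-dimethoxy-2-methylbut-2-enal
Product: 3 (2E,4R)-1,1-dimethoxy-3-methylhepta-2,6-dien-4-ol, via diisopinocampheylborinate ester 2 (not isolated)
Conditions: (+)-Ipc2BOMe [from (−)-α-pinene], allylMgBr, Et2O, 0 °C → rt; then 1, −78 °C; then NaOH, H2O2, rt
Reagents that add atoms: allylmagnesium bromide, C=CC[Mg]Br
Why: Brown asymmetric allylboration: the B-allyl reagent from (−)-α-pinene should transfer allyl through a chair Zimmerman–Traxler transition state to the Re face of the α-methyl enal, which sets C8 as R under reagent control, and the acetal is inert to the reagent and to the alkaline peroxide work-up.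

**Step 2**
Reactants: 3 (2E,4R)-1,1-dimethoxy-3-methylhepta-2,6-dien-4-ol
Product: 4 tert-butyl{[(2E,4R)-1,1-dimethoxy-3-methylhepta-2,6-dien-4-yl]oxy}dimethylsilane
Conditions: TBSCl, imidazole, DMF, rt
Reagents that add atoms: tert-butyldimethylsilyl chloride, CC(C)(C)[Si](C)(C)Cl
Why: Silyl ether formation on a secondary allylic alcohol under neutral imidazole conditions that leave the dimethyl acetal intact; no stereocentre is touched.

**Step 3**
Reactants: 4 tert-butyl{[(2E,4R)-1,1-dimethoxy-3-methylhepta-2,6-dien-4-yl]oxy}dimethylsilane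
Product: 5 (2E,4R)-4-[(tert-butyldimethylsilyl)oxy]-3-methylhepta-2,6-dienal
Conditions: PPTS (cat.), acetone/H2O, rt
Reagents that add atoms: water, O
Why: Acid-catalysed acetal hydrolysis, which is fast for an allylic acetal under conditions too mild to cleave the secondary TBS ether or to move the conjugated E alkene; C8 is untouched.

**Step 4**
Reactants: 5 (2E,4R)-4-[(tert-butyldimethylsilyl)oxy]-3-methylhepta-2,6-dienal; 6 ethyl 3-methylbut-2-enoate
Product: 9 6-[(1E,3R)-3-[(tert-butyldimethylsilyl)oxy]-2-methylhexa-1,5-dien-1-yl]-4-methyl-5,6-dihydro-2H-pyran-2-one (both C6 epimers), via lithium dienolate 7 (not isolated), via lithium aldolate 8 (not isolated)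
Conditions: LDA, THF, −78 °C; 6; DMPU; then 5, −78 → 0 °C; aq. NH4Cl
Reagents that add atoms: none
Why: LDA removes a γ-proton of 6 (the methyl cis to the ester) to give cross-conjugated dienolate 7; addition through its α-carbon is reversible, whereas addition of the γ-carbon (C4) to the aldehyde carbon (C5) gives aldolate 8, whose alkoxide closes irreversibly on the ester with loss of ethoxide. The closest known reaction type is the vinylogous aldol–lactonisation of lithium dienolates of 3-methylbut-2-enoates with aldehydes in THF with a polar co-solvent, which gives 4-methyl-5,6-dihydropyran-2-ones directly (used for steroidal δ-lactone side chains). The one ring closed is the six-membered lactone, formed by 6-exo-trig O-acylation; it can form only from the enoate in which C1 and C4 are cis, so the Z geometry of C2=C3 is fixed by the ring and not by the aldol step. The new stereocentre at C5 is not controlled and need not be, because step 5 converts it into a CH2. The step needs 1,2- over 1,4-addition (secured by the β,β-disubstituted enal, lithium counter-ion and low temperature), γ- over α-attack (secured by the reversibility of the α-aldol and the lactonisation sink), and addition faster than γ-deprotonation of 5 (low temperature, cold quench). In one operation it should deliver the C4–C5 bond, the complete C1–C10 carbon chain and the Z-trisubstituted alkene.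

**Step 5**
Reactants: 9 6-[(1E,3R)-3-[(tert-butyldimethylsilyl)oxy]-2-methylhexa-1,5-dien-1-yl]-4-methyl-5,6-dihydro-2H-pyran-2-one
Product: 10 (2Z,6E,8R)-8-[(tert-butyldimethylsilyl)oxy]-3,7-dimethylundeca-2,6,10-trienoic acid
Conditions: Pd(PPh3)4 (cat.), NaBH4, THF, 0 °C → rt; then cold dil. HCl to pH 3
Reagents that add atoms: none
Why: Palladium-catalysed allylic hydrogenolysis (Tsuji–Trost ionisation, then hydride transfer): Pd(0) should ionise the only allylic ester C–O bond (C5–O) and borohydride-derived hydride should enter at the less substituted allyl terminus C5, which removes the C5 stereocentre, keeps C6=C7 (E) in place and frees the (Z)-acid whose geometry was fixed by the ring.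

**Step 6**
Reactants: 10 (2Z,6E,8R)-8-[(tert-butyldimethylsilyl)oxy]-3,7-dimethylundeca-2,6,10-trienoic acid
Product: 11 (2Z,6E,8R)-8-[(tert-butyldimethylsilyl)oxy]-3,7-dimethylundeca-2,6,10-trien-1-ol
Conditions: LiAlH4, THF, 0 °C → rt; Fieser work-up
Reagents that add atoms: none
Why: Hydride reduction of a carboxylic acid with LiAlH4, which for a β,β-disubstituted acrylic acid should give the allylic alcohol without conjugate reduction or loss of the Z geometry; the silyl ether and isolated alkenes are inert.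

**Step 7**
Reactants: 11 (2Z,6E,8R)-8-[(tert-butyldimethylsilyl)oxy]-3,7-dimethylundeca-2,6,10-trien-1-ol
Product: 12 (2Z,6E,8R)-8-[(tert-butyldimethylsilyl)oxy]-3,7-dimethylundeca-2,6,10-trien-1-yl benzoate
Conditions: BzCl, Et3N, DMAP (cat.), CH2Cl2, 0 °C
Reagents that add atoms: benzoyl chloride, O=C(Cl)c1ccccc1
Why: DMAP-catalysed acylation of the primary allylic alcohol installs the benzoate of the target; no stereo-element is affected.

**Step 8**
Reactants: 13 2-deoxy-D-ribose
Product: 14 2-deoxy-D-ribono-1,4-lactone [(4S,5R)-4-hydroxy-5-(hydroxymethyl)oxolan-2-one]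
Conditions: Br2, H2O, rt
Reagents that add atoms: none
Why: Bromine-water oxidation of the aldose hemiacetal to the aldono-γ-lactone closes the butyrolactone of the target by 5-exo lactonisation; C12 (S) and C13 (R) are the sugar C3 and C4 and are taken unchanged from the chiral pool.

**Step 9**
Reactants: 14 2-deoxy-D-ribono-1,4-lactone
Product: 15 (4S,5R)-4-[(tert-butyldimethylsilyl)oxy]-5-{[(tert-butyldimethylsilyl)oxy]methyl}oxolan-2-one
Conditions: TBSCl (2.5 equiv), imidazole, DMF, rt
Reagents that add atoms: tert-butyldimethylsilyl chloride, CC(C)(C)[Si](C)(C)Cl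
Why: Silyl ether formation on both hydroxyl groups under standard imidazole conditions; the stereocentres are not involved.

**Step 10**
Reactants: 15 (4S,5R)-4-[(tert-butyldimethylsilyl)oxy]-5-{[(tert-butyldimethylsilyl)oxy]methyl}oxolan-2-one
Product: 16 (4S,5R)-4-[(tert-butyldimethylsilyl)oxy]-5-(hydroxymethyl)oxolan-2-one
Conditions: TFA/H2O/THF (1:1:4), 0 °C
Reagents that add atoms: none
Why: Selective acid-catalysed desilylation: the primary TBS ether should be cleaved faster than the hindered secondary one, and the lactone is stable to aqueous acid at 0 °C.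

**Step 11**
Reactants: 16 (4S,5R)-4-[(tert-butyldimethylsilyl)oxy]-5-(hydroxymethyl)oxolan-2-one
Product: 17 (2S,3S)-3-[(tert-butyldimethylsilyl)oxy]-5-oxooxolane-2-carbaldehyde
Conditions: Dess–Martin periodinane, CH2Cl2, 0 °C → rt; used crude
Reagents that add atoms: none
Why: Dess–Martin oxidation of the primary alcohol under non-basic conditions, which should spare the α-stereocentre (C13) and the β-silyloxy group of the aldehyde.

**Step 12**
Reactants: 17 (2S,3S)-3-[(tert-butyldimethylsilyl)oxy]-5-oxooxolane-2-carbaldehyde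
Product: 18 (4S,5R)-4-[(tert-butyldimethylsilyl)oxy]-5-(2-methylprop-1-en-1-yl)oxolan-2-one
Conditions: i-PrPPh3+ I−, n-BuLi, THF, 0 °C; then 17, −78 → 0 °C
Reagents that add atoms: isopropyltriphenylphosphonium iodide, CC(C)[P+](c1ccccc1)(c1ccccc1)c1ccccc1.[I-]
Why: Wittig olefination with the non-stabilised isopropylidene ylide; addition to the aldehyde at −78 °C should outrun enolisation, so C13 is not epimerised, the β-silyloxy group is not eliminated, and the lactone carbonyl is left alone.

**Step 13**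
Reactants: 18 (4S,5R)-4-[(tert-butyldimethylsilyl)oxy]-5-(2-methylprop-1-en-1-yl)oxolan-2-one
Product: 20 (3S,4S,5R)-4-[(tert-butyldimethylsilyl)oxy]-3-[(dimethylamino)methyl]-5-(2-methylprop-1-en-1-yl)oxolan-2-one, via lithium enolate 19 (not isolated)
Conditions: LDA, THF, −78 °C; then Me2N+=CH2 I−, −78 → −20 °C
Reagents that add atoms: Eschenmoser's salt (N,N-dimethylmethyleneiminium iodide), C=[N+](C)C.[I-]
Why: Mannich reaction of the lactone lithium enolate with Eschenmoser's salt; the electrophile should enter anti to the C12 silyloxy group (inconsequential, since the centre becomes sp2 in step 14), and at −78 °C the β-silyloxy enolate should not eliminate.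

**Step 14**
Reactants: 20 (3S,4S,5R)-4-[(tert-butyldimethylsilyl)oxy]-3-[(dimethylamino)methyl]-5-(2-methylprop-1-en-1-yl)oxolan-2-one
Product: 22 (4S,5R)-4-[(tert-butyldimethylsilyl)oxy]-3-methylidene-5-(2-methylprop-1-en-1-yl)oxolan-2-one, via methiodide 21 (not isolated)
Conditions: MeI, MeOH, rt; then DBU, CH2Cl2, 0 °C
Reagents that add atoms: none
Why: N-Quaternisation followed by E1cB (Hofmann-type) elimination of trimethylamine gives the exo-methylene lactone; the much poorer silyloxy leaving group on C12 should stay.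

**Step 15**
Reactants: 12 (2Z,6E,8R)-8-[(tert-butyldimethylsilyl)oxy]-3,7-dimethylundeca-2,6,10-trien-1-yl benzoate; 22 (4S,5R)-4-[(tert-butyldimethylsilyl)oxy]-3-methylidene-5-(2-methylprop-1-en-1-yl)oxolan-2-one
Product: 23 (2Z,6E,8R)-8-[(tert-butyldimethylsilyl)oxy]-10-[(3E,4S,5R)-4-[(tert-butyldimethylsilyl)oxy]-5-(2-methylprop-1-en-1-yl)-2-oxooxolan-3-ylidene]-3,7-dimethyldeca-2,6-dien-1-yl benzoate
Conditions: Hoveyda–Grubbs II (10 mol %), 2,6-dichloro-1,4-benzoquinone (20 mol %), 22 (2 equiv), CH2Cl2, 40 °C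
Reagents that add atoms: none
Why: Olefin cross-metathesis between the monosubstituted terminal alkene of 12 and the 1,1-disubstituted methylene of 22 (the trisubstituted alkenes should be inert under these conditions); the E alkylidene, with C9 anti to the lactone carbonyl, is the thermodynamically favoured isomer expected for α-alkylidene-γ-butyrolactones, and the benzoquinone suppresses Ru–H double-bond migration.

**Step 16**
Reactants: 23 the bis-TBS ether from step 15
Product: 24 (2Z,6E,8R)-8-hydroxy-10-[(3E,4S,5R)-4-hydroxy-5-(2-methylprop-1-en-1-yl)-2-oxooxolan-3-ylidene]-3,7-dimethyldeca-2,6-dien-1-yl benzoate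
Conditions: HF·pyridine, pyridine/THF, 0 °C → rt
Reagents that add atoms: none
Why: Fluoride-mediated desilylation of both TBS ethers under buffered conditions that spare the benzoate and the alkylidene lactone; in the E isomer the C8 hydroxyl cannot translactonise onto C20, and no stereocentre is affected.

**Step 17**
Reactants: 24 the diol from step 16
Product: 25 (2Z,6E,8R)-8-acetoxy-10-[(3E,4S,5R)-4-acetoxy-5-(2-methylprop-1-en-1-yl)-2-oxooxolan-3-ylidene]-3,7-dimethyldeca-2,6-dien-1-yl benzoate (CNP0262857.1)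
Conditions: Ac2O, pyridine, DMAP (cat.), CH2Cl2, 0 °C → rt
Reagents that add atoms: acetic anhydride, CC(=O)OC(C)=O
Why: DMAP-catalysed acetylation of the two secondary alcohols (C8 and C12) with retention at both carbinol centres should give the target.

**Compound list**
1 | (E)-4,4-dimethoxy-2-methylbut-2-enal | O=C/C(C)=C/C(OC)OC | starting material
2 | bis(isopinocampheyl)borinate ester of 3 | B([C@H]1C[C@H]2C[C@@H]([C@@H]1C)C2(C)C)([C@H]1C[C@H]2C[C@@H]([C@@H]1C)C2(C)C)O[C@H](CC=C)/C(C)=C/C(OC)OC | intermediate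
3 | (2E,4R)-1,1-dimethoxy-3-methylhepta-2,6-dien-4-ol | O[C@H](CC=C)/C(C)=C/C(OC)OC | intermediate
4 | tert-butyl{[(2E,4R)-1,1-dimethoxy-3-methylhepta-2,6-dien-4-yl]oxy}dimethylsilane | CC(C)(C)[Si](C)(C)O[C@H](CC=C)/C(C)=C/C(OC)OC | intermediate
5 | (2E,4R)-4-[(tert-butyldimethylsilyl)oxy]-3-methylhepta-2,6-dienal | CC(C)(C)[Si](C)(C)O[C@H](CC=C)/C(C)=C/C=O | intermediate
6 | ethyl 3-methylbut-2-enoate | CCOC(=O)C=C(C)C | starting material
7 | lithium dienolate of 6 (lithium 1-ethoxy-3-methylbuta-1,3-dien-1-olate) | C=C(C)C=C([O-])OCC.[Li+] | intermediate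
8 | lithium alkoxide of ethyl (2Z,6E,8R)-8-[(tert-butyldimethylsilyl)oxy]-5-hydroxy-3,7-dimethylundeca-2,6,10-trienoate (C5 epimers) | CC(C)(C)[Si](C)(C)O[C@H](CC=C)/C(C)=C/C([O-])C/C(C)=C\C(=O)OCC.[Li+] | intermediate
9 | 6-[(1E,3R)-3-[(tert-butyldimethylsilyl)oxy]-2-methylhexa-1,5-dien-1-yl]-4-methyl-5,6-dihydro-2H-pyran-2-one (C6 epimers) | CC(C)(C)[Si](C)(C)O[C@H](CC=C)/C(C)=C/C1CC(C)=CC(=O)O1 | intermediate
10 | (2Z,6E,8R)-8-[(tert-butyldimethylsilyl)oxy]-3,7-dimethylundeca-2,6,10-trienoic acid | CC(C)(C)[Si](C)(C)O[C@H](CC=C)/C(C)=C/CC/C(C)=C\C(=O)O | intermediate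
11 | (2Z,6E,8R)-8-[(tert-butyldimethylsilyl)oxy]-3,7-dimethylundeca-2,6,10-trien-1-ol | CC(C)(C)[Si](C)(C)O[C@H](CC=C)/C(C)=C/CC/C(C)=C\CO | intermediate
12 | (2Z,6E,8R)-8-[(tert-butyldimethylsilyl)oxy]-3,7-dimethylundeca-2,6,10-trien-1-yl benzoate | CC(C)(C)[Si](C)(C)O[C@H](CC=C)/C(C)=C/CC/C(C)=C\COC(=O)c1ccccc1 | intermediate
13 | 2-deoxy-D-ribose (open-chain form, (3S,4R)-3,4,5-trihydroxypentanal) | O=CC[C@H](O)[C@H](O)CO | starting material
14 | 2-deoxy-D-ribono-1,4-lactone, (4S,5R)-4-hydroxy-5-(hydroxymethyl)oxolan-2-one | C1C(=O)O[C@H](CO)[C@H]1O | intermediate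
15 | (4S,5R)-4-[(tert-butyldimethylsilyl)oxy]-5-{[(tert-butyldimethylsilyl)oxy]methyl}oxolan-2-one | C1C(=O)O[C@H](CO[Si](C)(C)C(C)(C)C)[C@H]1O[Si](C)(C)C(C)(C)C | intermediate
16 | (4S,5R)-4-[(tert-butyldimethylsilyl)oxy]-5-(hydroxymethyl)oxolan-2-one | C1C(=O)O[C@H](CO)[C@H]1O[Si](C)(C)C(C)(C)C | intermediate
17 | (2S,3S)-3-[(tert-butyldimethylsilyl)oxy]-5-oxooxolane-2-carbaldehyde | C1C(=O)O[C@H](C=O)[C@H]1O[Si](C)(C)C(C)(C)C | intermediate
18 | (4S,5R)-4-[(tert-butyldimethylsilyl)oxy]-5-(2-methylprop-1-en-1-yl)oxolan-2-one | C1C(=O)O[C@H](C=C(C)C)[C@H]1O[Si](C)(C)C(C)(C)C | intermediate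
19 | lithium enolate of 18 | C1=C([O-])O[C@H](C=C(C)C)[C@H]1O[Si](C)(C)C(C)(C)C.[Li+] | intermediate
20 | (3S,4S,5R)-4-[(tert-butyldimethylsilyl)oxy]-3-[(dimethylamino)methyl]-5-(2-methylprop-1-en-1-yl)oxolan-2-one | CN(C)C[C@@H]1C(=O)O[C@H](C=C(C)C)[C@H]1O[Si](C)(C)C(C)(C)C | intermediate
21 | trimethylammonium iodide (methiodide) of 20 | C[N+](C)(C)C[C@@H]1C(=O)O[C@H](C=C(C)C)[C@H]1O[Si](C)(C)C(C)(C)C.[I-] | intermediate
22 | (4S,5R)-4-[(tert-butyldimethylsilyl)oxy]-3-methylidene-5-(2-methylprop-1-en-1-yl)oxolan-2-one | C=C1C(=O)O[C@H](C=C(C)C)[C@H]1O[Si](C)(C)C(C)(C)C | intermediate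
23 | (2Z,6E,8R)-8-[(tert-butyldimethylsilyl)oxy]-10-[(3E,4S,5R)-4-[(tert-butyldimethylsilyl)oxy]-5-(2-methylprop-1-en-1-yl)-2-oxooxolan-3-ylidene]-3,7-dimethyldeca-2,6-dien-1-yl benzoate | CC(C)(C)[Si](C)(C)O[C@H](C/C=C1/C(=O)O[C@H](C=C(C)C)[C@H]1O[Si](C)(C)C(C)(C)C)/C(C)=C/CC/C(C)=C\COC(=O)c1ccccc1 | intermediate
24 | (2Z,6E,8R)-8-hydroxy-10-[(3E,4S,5R)-4-hydroxy-5-(2-methylprop-1-en-1-yl)-2-oxooxolan-3-ylidene]-3,7-dimethyldeca-2,6-dien-1-yl benzoate | O[C@H](C/C=C1/C(=O)O[C@H](C=C(C)C)[C@H]1O)/C(C)=C/CC/C(C)=C\COC(=O)c1ccccc1 | intermediate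
25 | (2Z,6E,8R)-8-acetoxy-10-[(3E,4S,5R)-4-acetoxy-5-(2-methylprop-1-en-1-yl)-2-oxooxolan-3-ylidene]-3,7-dimethyldeca-2,6-dien-1-yl benzoate (CNP0262857.1) | CC(=O)O[C@H](C/C=C1/C(=O)O[C@H](C=C(C)C)[C@H]1OC(C)=O)/C(C)=C/CC/C(C)=C\COC(=O)c1ccccc1 | target

**Step count and risks**
Total: 17 steps. Longest linear sequence: 10 steps (steps 1–7, then 15–17; the lactone branch, steps 8–14 then 15–17, is equally long).

Three steps most likely to fail:

1. Step 15 (cross-metathesis). The methylene of 22 is 1,1-disubstituted, electron-poor and flanked by the silyloxy-bearing carbon, so productive metathesis may be slow. Homodimerisation of 12, Ru–H migration of the exo double bond into the ring, or incomplete E control could then dominate. Fallback, a temporary silicon tether that makes the metathesis intramolecular and fixes the geometry by ring size: 12 is desilylated (HF·pyridine) to (2Z,6E,8R)-8-hydroxy-3,7-dimethylundeca-2,6,10-trien-1-yl benzoate F1, and 22 is desilylated in the same way to (4S,5R)-4-hydroxy-3-methylidene-5-(2-methylprop-1-en-1-yl)oxolan-2-one F2. F2 is treated with i-Pr2SiCl2/imidazole and the resulting chlorosilane is trapped with F1 to give the mixed diisopropylsilylene bis-ether F3. Ring-closing metathesis (Grubbs II, dilute toluene, 80 °C) should close the eight-membered 1,3-dioxa-2-silacyclooct-5-ene F4, in which the ring alkene C10=C11 must be cis (C9 syn to C12), which is exactly the E alkylidene geometry. HF·pyridine then removes the tether and gives diol 24, where the route is rejoined before step 17.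

2. Step 5 (reductive opening of the allylic lactone). β-Hydride elimination from the π-allyl palladium intermediate would give a conjugated trienoic acid; hydride delivery at the more substituted allyl terminus or conjugate reduction of the enoate are further risks. Fallback, which forms the C4–C5 bond by alkylation so that C5 never carries oxygen: enal 5 is reduced under Luche conditions to (2E,4R)-4-[(tert-butyldimethylsilyl)oxy]-3-methylhepta-2,6-dien-1-ol F5, which CBr4/PPh3 converts into the allylic bromide F6. The dianion of methyl acetoacetate (NaH, then n-BuLi, THF, 0 °C) is alkylated at its γ-carbon by F6 to give methyl (6E,8R)-8-[(tert-butyldimethylsilyl)oxy]-7-methyl-3-oxoundeca-6,10-dienoate F7. Enol phosphorylation under amine conditions (Et3N, DMAP, HMPA, (EtO)2P(O)Cl) should give the (2E)-enol phosphate F8, and Me2CuLi (Et2O, −78 → −45 °C) should replace the phosphate with retention to give the methyl (2Z)-ester F9. DIBAL-H (CH2Cl2, −78 °C) then gives allylic alcohol 11, where the route is rejoined before step 7.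

3. Step 4 (key step). Kinetic α-addition of the dienolate may not funnel to the γ-adduct with an enal; γ-deprotonation of 5 would erode C8; the ethoxide set free could open lactone 9 by elimination to a trienoic acid. Fallback, which keeps the C4–C5 disconnection and the ring-locked Z alkene but builds the lactone in stages: the dianion of methyl acetoacetate adds through its γ-carbon to enal 5 (THF, −78 °C) to give the δ-hydroxy-β-keto ester methyl (6E,8R)-8-[(tert-butyldimethylsilyl)oxy]-5-hydroxy-7-methyl-3-oxoundeca-6,10-dienoate F10. Lactonisation (K2CO3, MeOH, then mild acidification) gives 6-[(1E,3R)-3-[(tert-butyldimethylsilyl)oxy]-2-methylhexa-1,5-dien-1-yl]oxane-2,4-dione F11. Tf2O/Et3N (CH2Cl2, −78 °C) gives the enol triflate F12, and Me2CuLi (THF, −78 °C) should substitute the triflate by addition–elimination to give lactone 9, where the route is rejoined before step 5.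

**Further compounds**
F1 | step 15 | (2Z,6E,8R)-8-hydroxy-3,7-dimethylundeca-2,6,10-trien-1-yl benzoate | O[C@H](CC=C)/C(C)=C/CC/C(C)=C\COC(=O)c1ccccc1
F2 | step 15 | (4S,5R)-4-hydroxy-3-methylidene-5-(2-methylprop-1-en-1-yl)oxolan-2-one | C=C1C(=O)O[C@H](C=C(C)C)[C@H]1O
F3 | step 15 | mixed diisopropylsilylene bis-ether of F1 (through O on C8) and F2 (through O on C12) | C=C1C(=O)O[C@H](C=C(C)C)[C@H]1O[Si](C(C)C)(C(C)C)O[C@H](CC=C)/C(C)=C/CC/C(C)=C\COC(=O)c1ccccc1
F4 | step 15 | eight-membered cyclic diisopropylsilylene ether of diol 24 (1,3-dioxa-2-silacyclooct-5-ene fused to the lactone at C11–C12) | O1[C@H](C/C=C2/C(=O)O[C@H](C=C(C)C)[C@H]2O[Si]1(C(C)C)C(C)C)/C(C)=C/CC/C(C)=C\COC(=O)c1ccccc1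
F5 | step 5 | (2E,4R)-4-[(tert-butyldimethylsilyl)oxy]-3-methylhepta-2,6-dien-1-ol | CC(C)(C)[Si](C)(C)O[C@H](CC=C)/C(C)=C/CO
F6 | step 5 | {[(4R,5E)-7-bromo-5-methylhepta-1,5-dien-4-yl]oxy}(tert-butyl)dimethylsilane | CC(C)(C)[Si](C)(C)O[C@H](CC=C)/C(C)=C/CBr
F7 | step 5 | methyl (6E,8R)-8-[(tert-butyldimethylsilyl)oxy]-7-methyl-3-oxoundeca-6,10-dienoate | CC(C)(C)[Si](C)(C)O[C@H](CC=C)/C(C)=C/CCC(=O)CC(=O)OC
F8 | step 5 | methyl (2E,6E,8R)-8-[(tert-butyldimethylsilyl)oxy]-3-[(diethoxyphosphoryl)oxy]-7-methylundeca-2,6,10-trienoate | CC(C)(C)[Si](C)(C)O[C@H](CC=C)/C(C)=C/CC/C(OP(=O)(OCC)OCC)=C\C(=O)OC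
F9 | step 5 | methyl (2Z,6E,8R)-8-[(tert-butyldimethylsilyl)oxy]-3,7-dimethylundeca-2,6,10-trienoate | CC(C)(C)[Si](C)(C)O[C@H](CC=C)/C(C)=C/CC/C(C)=C\C(=O)OC
F10 | step 4 | methyl (6E,8R)-8-[(tert-butyldimethylsilyl)oxy]-5-hydroxy-7-methyl-3-oxoundeca-6,10-dienoate (C5 epimers) | CC(C)(C)[Si](C)(C)O[C@H](CC=C)/C(C)=C/C(O)CC(=O)CC(=O)OC
F11 | step 4 | 6-[(1E,3R)-3-[(tert-butyldimethylsilyl)oxy]-2-methylhexa-1,5-dien-1-yl]oxane-2,4-dione | CC(C)(C)[Si](C)(C)O[C@H](CC=C)/C(C)=C/C1CC(=O)CC(=O)O1
F12 | step 4 | 2-[(1E,3R)-3-[(tert-butyldimethylsilyl)oxy]-2-methylhexa-1,5-dien-1-yl]-6-oxo-3,6-dihydro-2H-pyran-4-yl trifluoromethanesulfonate | CC(C)(C)[Si](C)(C)O[C@H](CC=C)/C(C)=C/C1CC(OS(=O)(=O)C(F)(F)F)=CC(=O)O1
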